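**Direct plan and its weak points**

A direct plan would set C2 by asymmetric alkynylation of the ring B aldehyde and attach ring A by Mitsunobu etherification (propargylic aryl ether A1). It would close ring C by gold-catalysed alkyne oxidation and Friedel–Crafts attack (chroman-3-one A2), then reduce the ketone to the cis alcohol, acylate and debenzylate.
Its weakest steps would be:
- the Mitsunobu displacement at a carbinol that is benzylic, propargylic and activated by a para-alkoxy group: ionisation would compete with SN2 and erode the only stereocentre set so far;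
- the gold carbene ring closure, which would be untested on an α-aryl ether and would leave C2 between an aryl group, O1 and a ketone, the most easily enolised position of the skeleton;
- the hydride reduction of that labile ketone on late material: C3 would rest on substrate control alone, and the basic alkoxide could epimerise C2 before it is trapped.

**Plan of the new route**

Cuts: ring A is cut, not ring C: C4a–C5 (ketene closure), C8–C8a (enolate addition to a lactone), C4a–C8a (hydroformylation), then C2–C3 (alkoxyallylboration).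
Ring order: ring B is bought; ring C arises first, as a δ-lactone whose carbonyl carbon is the future C8a; ring A arises last, folded from a masked triketide (a dioxinone) onto that lactone.
Enabling feature: ring A is a phloroglucinol, so C5, C7 and C8a are at the carbonyl oxidation level and C8a already carries O1; a lactone carbon plus an acetoacetyl ketene therefore maps onto C8a and C5–C8.
Why the weak steps vanish: both stereocentres come from one allylboration, and the C2–O1 bond is never made by substitution nor broken. No carbonyl ever flanks C2. The C3 ester is in place before ring A exists, so its phenols need no protection.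

Key step: step 5

Remark on the chemistry: the (−)-Ipc2B reagent from (+)-α-pinene is taken to attack the Si face of the aldehyde, as in the parent allyl- and alkoxyallylborations; lactols 6 and 13 are anomeric mixtures; allyl methoxymethyl ether is taken as commercial.

**Route**

Step 1
Reactants: 1 3,4-bis(benzyloxy)benzaldehyde; 2 allyl methoxymethyl ether
Product: 5 (1R,2R)-1-[3,4-bis(benzyloxy)phenyl]-2-(methoxymethoxy)but-3-en-1-ol, via allylborane 3 (not isolated), via borinate 4 (not isolated)
Conditions: 2, s-BuLi, THF, −78 °C; (−)-Ipc2BOMe; BF3·OEt2; then 1, −78 °C; NaOH, H2O2, 0 °C to rt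
Reagents that add atoms: none
Why: Brown (Z)-γ-alkoxyallylboration: the lithium-chelated (Z)-alkoxyallyl anion gives the (Z)-allylborane 3, whose chair (Zimmerman–Traxler) transition state turns the Z geometry into the syn relation of C2–OH and C3–OMOM, while the isopinocampheyl groups direct the allyl unit to the Si face of the aldehyde and so set both stereocentres of the target (2R,3R in flavan numbering) in one step.

Step 2
Reactants: 5 (1R,2R)-1-[3,4-bis(benzyloxy)phenyl]-2-(methoxymethoxy)but-3-en-1-ol
Product: 7 (5R,6R)-6-[3,4-bis(benzyloxy)phenyl]-5-(methoxymethoxy)tetrahydro-2H-pyran-2-one, via lactol 6 (not isolated)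
Conditions: Rh(acac)(CO)2 (2 mol%), Xantphos (4 mol%), CO/H2 1:1 (10 bar), toluene, 70 °C; vent; then Ag2CO3 on Celite, toluene, reflux
Reagents that add atoms: carbon monoxide, [C-]#[O+]
Why: Linear-selective rhodium/Xantphos hydroformylation places the formyl carbon (the future C8a) on the terminal carbon and the δ-hydroxy aldehyde closes to lactol 6, which Fétizon oxidation (neutral, specific for lactols) converts into the δ-lactone, so ring C is formed with O1 bound to C8a and without any reaction at C2 or C3.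

Step 3
Reactants: 7 (5R,6R)-6-[3,4-bis(benzyloxy)phenyl]-5-(methoxymethoxy)tetrahydro-2H-pyran-2-one; 8 4-(benzyloxy)benzoyl chloride
Product: 10 (2R,3R)-2-[3,4-bis(benzyloxy)phenyl]-6-oxotetrahydro-2H-pyran-3-yl 4-(benzyloxy)benzoate, via hydroxy lactone 9 (not isolated)
Conditions: Me2BBr, CH2Cl2, −78 °C; aq NaHCO3; crude 9, then 8, pyridine, DMAP (cat.), CH2Cl2, 0 °C
Reagents that add atoms: none
Why: Me2BBr cleaves the methoxymethyl acetal at −78 °C without touching the aryl benzyl ethers or the lactone, and the cis-hydroxy lactone 9 is acylated at once under DMAP catalysis so that it has no time to rearrange to the γ-lactone; no stereocentre is involved.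

Step 4
Reactants: 10 (2R,3R)-2-[3,4-bis(benzyloxy)phenyl]-6-oxotetrahydro-2H-pyran-3-yl 4-(benzyloxy)benzoate; 11 2,2,6-trimethyl-4H-1,3-dioxin-4-one
Product: 13 (2R,3R)-2-[3,4-bis(benzyloxy)phenyl]-6-[(2,2-dimethyl-4-oxo-4H-1,3-dioxin-6-yl)methyl]-6-hydroxytetrahydro-2H-pyran-3-yl 4-(benzyloxy)benzoate, via dienolate 12 (not isolated)
Conditions: 11 (2.2 equiv), LiN(iPr)2 (2.2 equiv), THF, −78 °C; then 10, −78 °C; AcOH, −78 °C
Reagents that add atoms: none
Why: Claisen-type addition of the lithium dienolate 12 through its exocyclic γ-carbon to the lactone carbonyl, which is far more electrophilic than the hindered, electron-rich aroyl ester; the lithium hemiketal is stable at −78 °C, so the reaction stops after one addition and a cold acidic quench avoids ring-opening and acyl shift.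

Step 5
Reactants: 13 (2R,3R)-2-[3,4-bis(benzyloxy)phenyl]-6-[(2,2-dimethyl-4-oxo-4H-1,3-dioxin-6-yl)methyl]-6-hydroxytetrahydro-2H-pyran-3-yl 4-(benzyloxy)benzoate
Product: 18 (2R,3R)-2-[3,4-bis(benzyloxy)phenyl]-5,7-dihydroxy-3,4-dihydro-2H-chromen-3-yl 4-(benzyloxy)benzoate, via enol ether 14 (not isolated), via acylketene 15 (not isolated), via dienylketene 16 (not isolated), via cyclohexadienone 17 (not isolated)
Conditions: pyridinium p-toluenesulfonate (10 mol%), 4 Å molecular sieves, toluene, 40 °C; then dilution to 0.005 M, 110 °C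
Reagents that add atoms: none
Why: Proposed new method: acid and sieves should first dehydrate hemiketal 13 to the push–pull enol ether 14, which fixes O1 on C8a by carbonyl addition and not by substitution, so C2 keeps its configuration; at 110 °C the dioxinone should lose acetone by retro-[4+2] to give acylketene 15, whose enol tautomer 16 (reached by 1,5-hydrogen shift from C4a or by acid-catalysed migration of the enol ether double bond into the ring) is a dienylketene. Thermal 6π-electrocyclisation of 16 then joins C4a to C5, and enolisation of dienone 17 gives the phloroglucinol ring. The closest known reactions are the generation of acylketenes from dioxinones with trapping and aromatisation in resorcylate synthesis, and the dienylketene electrocyclisation that ends the Danheiser and cyclobutenone benzannulations; what is new is that the dienylketene is reached from an acylketene through a cyclic enol ether. Ring C closes as a six-membered hemiketal (6-exo-trig attack of O1–H on the C8a ketone) followed by dehydration, and ring A by disrotatory 6π closure; no stereocentre is formed (C4a of 17 is lost on enolisation) and C2 and C3 are spectators. The step needs C-acylation at C4a in place of O-acylation to a 4-hydroxy-2-pyranone or intermolecular trapping: the first is secured because the C8a oxygen is O1 and carries no hydrogen once 14 has formed (hence dehydration before heating), the second by high dilution and by sieves that take up the water.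

Step 6
Reactants: 18 (2R,3R)-2-[3,4-bis(benzyloxy)phenyl]-5,7-dihydroxy-3,4-dihydro-2H-chromen-3-yl 4-(benzyloxy)benzoate
Product: 19 epicatechin 3-O-p-hydroxybenzoate, (2R,3R)-2-(3,4-dihydroxyphenyl)-5,7-dihydroxy-3,4-dihydro-2H-chromen-3-yl 4-hydroxybenzoate
Conditions: H2 (1 atm), Pd(OH)2/C, THF/MeOH 1:1, rt
Reagents that add atoms: none
Why: Catalytic hydrogenolysis removes the three O-benzyl groups while the secondary alkyl benzoate and the cyclic benzylic C2–O1 ether survive these mild conditions, as in the debenzylation of protected catechin esters, and neither stereocentre is touched.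

**Compound list**

1 | 3,4-bis(benzyloxy)benzaldehyde | O=Cc1ccc(OCc2ccccc2)c(OCc2ccccc2)c1 | starting material
2 | allyl methoxymethyl ether, 3-(methoxymethoxy)prop-1-ene | C=CCOCOC | starting material
3 | [(Z)-3-(methoxymethoxy)allyl]diisopinocampheylborane, Ipc groups from (+)-α-pinene | COCO/C=C\CB([C@@H]1C[C@@H]2C[C@H]([C@H]1C)C2(C)C)[C@@H]1C[C@@H]2C[C@H]([C@H]1C)C2(C)C | intermediate (not isolated)
4 | (1R,2R)-1-[3,4-bis(benzyloxy)phenyl]-2-(methoxymethoxy)but-3-en-1-yl diisopinocampheylborinate | COCO[C@@H]([C@H](OB([C@@H]1C[C@@H]2C[C@H]([C@H]1C)C2(C)C)[C@@H]1C[C@@H]2C[C@H]([C@H]1C)C2(C)C)c1ccc(OCc2ccccc2)c(OCc2ccccc2)c1)C=C | intermediate (not isolated)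
5 | (1R,2R)-1-[3,4-bis(benzyloxy)phenyl]-2-(methoxymethoxy)but-3-en-1-ol | COCO[C@@H]([C@H](O)c1ccc(OCc2ccccc2)c(OCc2ccccc2)c1)C=C | intermediate
6 | (5R,6R)-6-[3,4-bis(benzyloxy)phenyl]-5-(methoxymethoxy)tetrahydro-2H-pyran-2-ol (anomeric mixture) | COCO[C@@H]1CCC(O)O[C@@H]1c1ccc(OCc2ccccc2)c(OCc2ccccc2)c1 | intermediate (not isolated)
7 | (5R,6R)-6-[3,4-bis(benzyloxy)phenyl]-5-(methoxymethoxy)tetrahydro-2H-pyran-2-one | COCO[C@@H]1CCC(=O)O[C@@H]1c1ccc(OCc2ccccc2)c(OCc2ccccc2)c1 | intermediate
8 | 4-(benzyloxy)benzoyl chloride | O=C(Cl)c1ccc(OCc2ccccc2)cc1 | starting material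
9 | (5R,6R)-6-[3,4-bis(benzyloxy)phenyl]-5-hydroxytetrahydro-2H-pyran-2-one | O[C@@H]1CCC(=O)O[C@@H]1c1ccc(OCc2ccccc2)c(OCc2ccccc2)c1 | intermediate (not isolated)
10 | (2R,3R)-2-[3,4-bis(benzyloxy)phenyl]-6-oxotetrahydro-2H-pyran-3-yl 4-(benzyloxy)benzoate | O=C(O[C@@H]1CCC(=O)O[C@@H]1c1ccc(OCc2ccccc2)c(OCc2ccccc2)c1)c1ccc(OCc2ccccc2)cc1 | intermediate
11 | 2,2,6-trimethyl-4H-1,3-dioxin-4-one | CC1=CC(=O)OC(C)(C)O1 | starting material
12 | lithium 2,2-dimethyl-6-methylidene-6H-1,3-dioxin-4-olate (dienolate of 11) | [Li+].C=C1C=C([O-])OC(C)(C)O1 | intermediate (not isolated)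
13 | (2R,3R)-2-[3,4-bis(benzyloxy)phenyl]-6-[(2,2-dimethyl-4-oxo-4H-1,3-dioxin-6-yl)methyl]-6-hydroxytetrahydro-2H-pyran-3-yl 4-(benzyloxy)benzoate (anomeric mixture) | O=C(O[C@@H]1CCC(O)(CC2=CC(=O)OC(C)(C)O2)O[C@@H]1c1ccc(OCc2ccccc2)c(OCc2ccccc2)c1)c1ccc(OCc2ccccc2)cc1 | intermediate
14 | (2R,3R)-2-[3,4-bis(benzyloxy)phenyl]-6-[(2,2-dimethyl-4-oxo-4H-1,3-dioxin-6-yl)methylidene]tetrahydro-2H-pyran-3-yl 4-(benzyloxy)benzoate (either alkene geometry) | O=C(O[C@@H]1CCC(=CC2=CC(=O)OC(C)(C)O2)O[C@@H]1c1ccc(OCc2ccccc2)c(OCc2ccccc2)c1)c1ccc(OCc2ccccc2)cc1 | intermediate (not isolated)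
15 | (2R,3R)-2-[3,4-bis(benzyloxy)phenyl]-6-(2,4-dioxobut-3-en-1-ylidene)tetrahydro-2H-pyran-3-yl 4-(benzyloxy)benzoate | O=C(O[C@@H]1CCC(=CC(=O)C=C=O)O[C@@H]1c1ccc(OCc2ccccc2)c(OCc2ccccc2)c1)c1ccc(OCc2ccccc2)cc1 | intermediate (not isolated)
16 | (2R,3R)-2-[3,4-bis(benzyloxy)phenyl]-6-(2-hydroxy-4-oxobuta-1,3-dien-1-yl)-3,4-dihydro-2H-pyran-3-yl 4-(benzyloxy)benzoate | O=C(O[C@@H]1CC=C(C=C(O)C=C=O)O[C@@H]1c1ccc(OCc2ccccc2)c(OCc2ccccc2)c1)c1ccc(OCc2ccccc2)cc1 | intermediate (not isolated)
17 | (2R,3R)-2-[3,4-bis(benzyloxy)phenyl]-7-hydroxy-5-oxo-3,4,4a,5-tetrahydro-2H-chromen-3-yl 4-(benzyloxy)benzoate | O=C(O[C@@H]1CC2C(=O)C=C(O)C=C2O[C@@H]1c1ccc(OCc2ccccc2)c(OCc2ccccc2)c1)c1ccc(OCc2ccccc2)cc1 | intermediate (not isolated)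
18 | (2R,3R)-2-[3,4-bis(benzyloxy)phenyl]-5,7-dihydroxy-3,4-dihydro-2H-chromen-3-yl 4-(benzyloxy)benzoate | O=C(O[C@@H]1Cc2c(O)cc(O)cc2O[C@@H]1c1ccc(OCc2ccccc2)c(OCc2ccccc2)c1)c1ccc(OCc2ccccc2)cc1 | intermediate
19 | epicatechin 3-O-p-hydroxybenzoate, (2R,3R) | O=C(O[C@@H]1Cc2c(O)cc(O)cc2O[C@@H]1c1ccc(O)c(O)c1)c1ccc(O)cc1 | target

**Step count and risks**

Total step count: 6. Longest linear sequence: 6 steps (from 1).

Steps most likely to fail:

1. Step 5 (proposed new method). The acylketene may be captured at oxygen, by traces of water or by product phenols before the carbon–carbon closure, or the enol ether may fail to tautomerise to the dienylketene. Fallback: the ring closure would be changed from a thermal pericyclic to an anionic one. Enol ether 14, prepared as in the first stage of step 5 but isolated, would be heated in toluene with methanol (the known alcoholysis of dioxinone-derived acylketenes) to give methyl 4-[(5R,6R)-6-[3,4-bis(benzyloxy)phenyl]-5-{[4-(benzyloxy)benzoyl]oxy}tetrahydro-2H-pyran-2-ylidene]-3-oxobutanoate F1. F1 would then be closed with LiN(SiMe3)2 (3 equiv) in THF at −78 to 0 °C by intramolecular Claisen (Dieckmann-type) condensation of the C4a carbanion of the vinylogous ester onto the methyl ester, the base-mediated way of folding 3,5-dioxo ester derivatives into phloroglucinols. Acidification and enolisation would return to the route at 18.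

2. Step 4. Proton transfer from the lactone to the dienolate, attack at the aroyl ester, or ring-opening of the adduct followed by a 1,2-acyl shift from O3 to O1 may compete with clean addition. Fallback: the order of events would be changed so that no ester is present when the enolate is used. Dienolate 12 would be added to the methoxymethyl lactone 7 to give 6-{[(5R,6R)-6-[3,4-bis(benzyloxy)phenyl]-2-hydroxy-5-(methoxymethoxy)tetrahydro-2H-pyran-2-yl]methyl}-2,2-dimethyl-4H-1,3-dioxin-4-one F2. Dehydration (pyridinium p-toluenesulfonate, sieves) would lock O1 in the enol ether 6-{[(5R,6R)-6-[3,4-bis(benzyloxy)phenyl]-5-(methoxymethoxy)tetrahydro-2H-pyran-2-ylidene]methyl}-2,2-dimethyl-4H-1,3-dioxin-4-one F3. Me2BBr at −78 °C would free 6-{[(5R,6R)-6-[3,4-bis(benzyloxy)phenyl]-5-hydroxytetrahydro-2H-pyran-2-ylidene]methyl}-2,2-dimethyl-4H-1,3-dioxin-4-one F4, and acylation with 8 (pyridine, DMAP) would return to the route at 14, which is then heated as in the second stage of step 5.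

3. Step 3. Translactonisation of the free cis-hydroxy δ-lactone to the γ-lactone before it is acylated, or Lewis-acid ionisation at the benzylic lactone oxygen, may consume material. Fallback: the exchange of the protecting group for the ester would be moved to the acetal oxidation level, where no lactone can isomerise. Lactol 6 would be treated with HCl in methanol (from AcCl, 0 °C to rt), which should remove the methoxymethyl group and, under thermodynamic control, give the six-membered methyl acetal (2R,3R)-2-[3,4-bis(benzyloxy)phenyl]-6-methoxytetrahydro-2H-pyran-3-ol F5. Acylation with 8 (pyridine, DMAP) would give (2R,3R)-2-[3,4-bis(benzyloxy)phenyl]-6-methoxytetrahydro-2H-pyran-3-yl 4-(benzyloxy)benzoate F6. Direct oxidation of the cyclic acetal with mCPBA and BF3·OEt2 (cat.) in CH2Cl2 would return to the route at 10.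

**Further compounds**

F1 | step 5 | methyl 4-[(5R,6R)-6-[3,4-bis(benzyloxy)phenyl]-5-{[4-(benzyloxy)benzoyl]oxy}tetrahydro-2H-pyran-2-ylidene]-3-oxobutanoate | O=C(O[C@@H]1CCC(=CC(=O)CC(=O)OC)O[C@@H]1c1ccc(OCc2ccccc2)c(OCc2ccccc2)c1)c1ccc(OCc2ccccc2)cc1
F2 | step 4 | 6-{[(5R,6R)-6-[3,4-bis(benzyloxy)phenyl]-2-hydroxy-5-(methoxymethoxy)tetrahydro-2H-pyran-2-yl]methyl}-2,2-dimethyl-4H-1,3-dioxin-4-one | COCO[C@@H]1CCC(O)(CC2=CC(=O)OC(C)(C)O2)O[C@@H]1c1ccc(OCc2ccccc2)c(OCc2ccccc2)c1
F3 | step 4 | 6-{[(5R,6R)-6-[3,4-bis(benzyloxy)phenyl]-5-(methoxymethoxy)tetrahydro-2H-pyran-2-ylidene]methyl}-2,2-dimethyl-4H-1,3-dioxin-4-one | COCO[C@@H]1CCC(=CC2=CC(=O)OC(C)(C)O2)O[C@@H]1c1ccc(OCc2ccccc2)c(OCc2ccccc2)c1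
F4 | step 4 | 6-{[(5R,6R)-6-[3,4-bis(benzyloxy)phenyl]-5-hydroxytetrahydro-2H-pyran-2-ylidene]methyl}-2,2-dimethyl-4H-1,3-dioxin-4-one | O[C@@H]1CCC(=CC2=CC(=O)OC(C)(C)O2)O[C@@H]1c1ccc(OCc2ccccc2)c(OCc2ccccc2)c1
F5 | step 3 | (2R,3R)-2-[3,4-bis(benzyloxy)phenyl]-6-methoxytetrahydro-2H-pyran-3-ol | O[C@@H]1CCC(OC)O[C@@H]1c1ccc(OCc2ccccc2)c(OCc2ccccc2)c1
F6 | step 3 | (2R,3R)-2-[3,4-bis(benzyloxy)phenyl]-6-methoxytetrahydro-2H-pyran-3-yl 4-(benzyloxy)benzoate | O=C(O[C@@H]1CCC(OC)O[C@@H]1c1ccc(OCc2ccccc2)c(OCc2ccccc2)c1)c1ccc(OCc2ccccc2)cc1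
A1 | direct plan | (S)-1-[3,4-bis(benzyloxy)phenyl]prop-2-yn-1-yl 3,5-bis(benzyloxy)phenyl ether | C#C[C@H](Oc1cc(OCc2ccccc2)cc(OCc2ccccc2)c1)c1ccc(OCc2ccccc2)c(OCc2ccccc2)c1
A2 | direct plan | (2R)-5,7-bis(benzyloxy)-2-[3,4-bis(benzyloxy)phenyl]chroman-3-one | O=C1Cc2c(OCc3ccccc3)cc(OCc3ccccc3)cc2O[C@@H]1c1ccc(OCc2ccccc2)c(OCc2ccccc2)c1
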